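**Assumption:** the 5-OH stays free in the alkylation because it is chelated to C4=O. Naringin hydrolysis and 7/4'-alkylation under mild conditions leave C2 (S) unracemised.

## Retrosynthetic overview
- Target **1** (8,3'-diprenylnaringenin) comes from bis-ether **2** by two photochemical O→C [1,3]-prenyl shifts. These form both aryl C–C bonds, at C8 and C3', in one operation.
- **2** comes from 7,4'-di-O-prenylation of (S)-naringenin **3**. The 7-OH and 4'-OH are the acidic phenols, and the 5-OH is chelated to C4=O.
- **3** comes from acid hydrolysis of naringin **4**, a cheap citrus glycoside. No ring is built, because the (S)-chromanone core and its C2 stereocentre come intact from **4**, and the prenyl groups are added last.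

## Route

**Step 1**
Reactants: 4, naringin (naringenin 7-O-α-L-rhamnopyranosyl-(1→2)-β-D-glucopyranoside)
Product: 3, (S)-naringenin
Conditions: 2 M HCl, EtOH/H2O (1:1), 85 °C, 4 h
Reagents that add atoms: none (water and HCl only cleave the glycosidic bond, and the sugars leave as by-products)
Why: Acid-catalysed glycoside hydrolysis releases the aglycone. Flavanones are configurationally stable in acid, because ring-opening to the chalcone needs base, so C2 (S) is retained.

**Step 2**
Reactants: 3, (S)-naringenin; 5, prenyl bromide
Product: 2, (S)-7,4'-di-O-prenylnaringenin
Conditions: 5 (2.3 equiv), K2CO3 (2.5 equiv), acetone, rt, 12 h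
Reagents that add atoms: prenyl bromide, CC(C)=CCBr
Why: Williamson O-alkylation occurs at the acidic 7-OH and 4'-OH. The chelated 5-OH does not react. The 7-phenoxide disfavours retro-oxa-Michael ring opening, and rt with a weak base keeps C2 intact.

**Step 3**
Reactants: 2
Product: 1, Euchrestaflavanone A
Conditions: hν (300 nm Rayonet), degassed cyclohexane/CH2Cl2 (3:1), 10 °C, 8 h; then silica/prep-HPLC to remove the 6-prenyl isomer
Reagents that add atoms: none (isomerisation)
Why: Proposed new method: photo-Claisen-type double O→C [1,3]-prenyl migration on a flavanone bis(prenyl) ether.
- Mechanism: excitation of the 7-alkoxy-chromanone chromophore and of the 4-alkoxyphenyl ring homolyses the ArO–CH2 bond. This gives a caged aryloxyl/prenyl radical pair, which recombines at the ortho carbon by the primary prenyl terminus. Bonding through the tertiary terminus is sterically disfavoured at these di-ortho-substituted positions.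
- Tautomerisation: the resulting cyclohexadienone tautomerises to the phenol.
- B ring: the para position C1' is substituted, so only C3' (ortho) can give a re-aromatisable product.
- A ring: the cage favours C8, which is flanked by O7 and O1 and has high radical spin density. This mirrors the C8 preference of thermal Claisen rearrangement of 7-allyloxychromones.
- Closest known reaction: the photo-Claisen (photo-Fries-type) rearrangement of aryl allyl ethers. It has not been shown on flavanone bis-ethers.
- Stereochemistry: C2–H is not involved, so (S) is retained. No new stereocentre is formed.

## Compound list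
1 | Euchrestaflavanone A, (S)-8,3'-diprenylnaringenin | CC(C)=CCc1cc([C@@H]2CC(=O)c3c(O)cc(O)c(CC=C(C)C)c3O2)ccc1O | target
2 | (S)-7,4'-di-O-prenylnaringenin | CC(C)=CCOc1ccc([C@@H]2CC(=O)c3c(O)cc(OCC=C(C)C)cc3O2)cc1 | intermediate
3 | (S)-naringenin | Oc1ccc([C@@H]2CC(=O)c3c(O)cc(O)cc3O2)cc1 | intermediate
4 | naringin | O(c1cc(O)c2C(=O)C[C@@H](c3ccc(O)cc3)Oc2c1)[C@@H]4O[C@H](CO)[C@@H](O)[C@H](O)[C@H]4O[C@@H]5O[C@@H](C)[C@H](O)[C@@H](O)[C@H]5O | starting material
5 | prenyl bromide (1-bromo-3-methylbut-2-ene) | CC(C)=CCBr | starting material

## Totals
Total steps: 3. Longest linear sequence: 3.

## Three steps most likely to fail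
1. **Step 3 (proposed new step).** Risks are C6-versus-C8 selectivity, reverse-prenyl isomers, incomplete double migration, photodegradation, and photoracemisation at C2.
   - Fallback (known chemistry): alkylate **3** with allyl bromide/K2CO3 to give the 7,4'-di-O-allyl ether. Do a double aromatic Claisen rearrangement (PhNEt2, microwave, about 200 °C), which is C8-selective for 7-allyloxychromones and ortho-selective on the B ring. Then do cross-metathesis with 2-methyl-2-butene (Hoveyda–Grubbs II) to convert both allyl groups to prenyl.
2. **Step 2.** Risks are partial racemisation through the chalcone, or C- and 5-O-alkylation.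
   - Fallback: replace the base-mediated SN2 with neutral Mitsunobu etherification (prenol, PPh3, DIAD, THF, 0 °C).
3. **Step 1.** Risks are incomplete hydrolysis or small ee erosion.
   - Fallback: skip the hydrolysis and start from commercial (S)-naringenin, recrystallised to upgrade the ee.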